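The earlier runs and the new flask are calculated for an exercise, and the scatter is random.

- I began from how slowly Thursday's substrate went, and set that flask's clocks in order, from fast to slow.

| setting | Thursday's | epsilon | beta |
|---|---|---|---|
| substrate | 0.010 M | 0.010 M | 0.010 M |
| reagent | 4 equiv | 4.00 equiv | 4.00 equiv |
| scavenger | 1.1 equiv | 1.60 equiv | 1.20 equiv |
| remark | run made earlier |  |  |
| time |  | 5.0 h | 5.0 h |
- Thursday's (time / h: substrate / %, mono adduct / %): 0.667: 75, 22; 1.33: 56, 17; 2.00: 42, 19; 3.00: 33, 15; 4.00: 20, 11; 5.00: 20, 10

(readings scatter by 2 percentage points)
- no earlier run changes the charge of scavenger; that part of a forecast is a guess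
- part of the substrate that has reacted at the end, epsilon
- part of the substrate that has reacted at the end, beta
- what raising the equivalents of scavenger from its lowest to its highest value here does to the part of the substrate that has reacted (changes below 5 percentage points count as none) (no change / it falls / it rises)

- Mono adduct came first on my ladder: at 2.00 h in Thursday's run it read 19% against 42% of substrate.
- Substrate came next, with an early pseudo-first-order constant, read from that same reading, of 0.434 h⁻¹, so a half-life of 1.60 h.
- Taking mono adduct as used about as fast as it was made, I read 0.959 h⁻¹ and a half-life of 0.723 h, shorter than the substrate's, so in Thursday's run it followed the substrate and set no clock of its own.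
- Thursday's run itself, at 5.00 h, was the slowest rung, longer than both half-lives, so I needed one number for the whole sagging curve.
- I kept 0.322 h⁻¹, the mean first-order constant of substrate over Thursday's run, the one that carries the charge to the share read at the end.
- Its error lay mid-run: at 2.00 h it left 52.5% against the 42% read, 11 percentage points out, so I trusted it for the end of a run of that length and no earlier.
- Epsilon and beta have Thursday's substrate and reagent charges and its length, so I reckoned 80.0% reacted in each; that scavenger changes nothing was my guess.
- The forecast gave 83% for epsilon, 81% for beta and no change, adding "More scavenger might help slightly, but this is a guess"; for epsilon that is 3 points above mine.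

    reagent + triple product → tetra adduct + released group (k = 0.150 M⁻¹ min⁻¹)
    reagent + bis adduct → triple product + released group (k = 1.20 M⁻¹ min⁻¹)
    reagent + mono adduct → bis adduct + released group (k = 0.590 M⁻¹ min⁻¹)
    scavenger + released group → scavenged by-product (k = 110 M⁻¹ min⁻¹)
    substrate + reagent → mono adduct + released group (k = 0.220 M⁻¹ min⁻¹)
    reagent + released group ⇌ idle adduct, settled at all times (K = 78.0 M⁻¹)

- Epsilon gave 80.0% and beta 78.9%, so raising the scavenger from beta's charge to epsilon's moved the answer by 1.1 points, less than the 5 points that counts as a change, and the verdict was no change. Reagent cut to 3.39 equiv moved epsilon's answer by 5 points. For the neighbour flask with 0.0060 M of substrate at the same equivalents, I scaled the mean constant with the charge to 0.193 h⁻¹, which gives 61.9% reacted against the 69.5% it gave. That neighbour ended with 52% of its reagent free, against 32.2% in epsilon.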